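In the target, rings A and B share only the quaternary carbon C6, and the chlorine-bearing C3 lies opposite C6 across ring B (a 1,4 relationship): exactly what arises when the α-carbon of an aldehyde is built into a cyclohexenone with a vinyl ketone. Everything therefore rests on disconnecting C5–C6 and C1–C2. In one operation a chiral primary amine converts a racemic ring-A aldehyde into a single enamine, adds it to methyl vinyl ketone and closes ring B by aldol condensation, creating the C6 stereocentre, ring B and the C3 carbonyl handle. The precursor is a gem-dimethylcyclohexenone vinylogous ester (ether on C8, ketone on C10) with the formyl group on C6.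

Key step: step 5

Remark (numbering): chamigrene numbering is used in the text (ring B = C1–C5 plus spiro C6; ring A = C6–C11 with C11 the gem-dimethyl carbon; C14 = exocyclic methylene carbon; C15 = methyl on C3); systematic names use spiro[5.5]undecane locants.
Remark (structures): the annulation substrate 8 is the 3-alkoxy-5-oxocyclohex-3-ene-1-carbaldehyde (ether on C8 next to the ring CH2, ketone on C10 next to the gem-dimethyl carbon), the only vinylogous ester arrangement that maps onto the target; the aldol closure is of the 6-(enolendo)-exo-trig kind, because the enol double bond of the methyl ketone lies inside the ring being formed.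
Remark (precursor design): the β-branched isobutyl enol ether is kept because it resists cleavage by HCl in step 8, and the formyl group is carried as its diisobutyl acetal so that acetal exchange during enol ether formation converges on one compound.
Assumption: one of the two pseudoenantiomeric cinchona amines is taken to give the (6R) spiro enone 11; a calibration run settles the choice.

Step 1
Reactants: 1 2,2-dimethoxyacetaldehyde; 2 1-(triphenylphosphoranylidene)propan-2-one
Product: 3 (E)-5,5-dimethoxypent-3-en-2-one
Conditions: CH2Cl2/H2O, rt
Reagents that add atoms: none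
Why: Wittig olefination of the aldehyde with the carbonyl-stabilised ylide is expected to give the (E)-enone and leaves the acetal untouched.

Step 2
Reactants: 3 (E)-5,5-dimethoxypent-3-en-2-one; 4 methyl 2-methylpropanoate (methyl isobutyrate)
Product: 6 (±)-5-(dimethoxymethyl)-4,4-dimethylcyclohexane-1,3-dione, via keto ester Michael adduct 5 (not isolated)
Conditions: 4, LiN(iPr)2, THF, −78 °C; 3, −78 → 0 °C; KOtBu, THF, 0 °C → rt; aq. HCl to pH 4, 0 °C
Reagents that add atoms: none
Why: The lithium enolate of the α,α-disubstituted ester should add in a conjugate (Michael) sense to the enone at the acetal-bearing carbon, and alkoxide-mediated equilibration to the methyl-ketone enolate then allows the Dieckmann-type Claisen cyclisation onto the ester, driven by deprotonation of the resulting 1,3-dione, the single stereocentre being formed as the racemate.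

Step 3
Reactants: 6 (±)-5-(dimethoxymethyl)-4,4-dimethylcyclohexane-1,3-dione
Product: 7 (±)-5-[bis(2-methylpropoxy)methyl]-6,6-dimethyl-3-(2-methylpropoxy)cyclohex-2-en-1-one
Conditions: i-BuOH (excess), p-toluenesulfonic acid monohydrate (cat.), PhMe, reflux, Dean–Stark trap
Reagents that add atoms: 2-methylpropan-1-ol (isobutanol), CC(C)CO
Why: Acid-catalysed enol etherification of the 1,3-dione under azeotropic water removal should place the ether on the less hindered carbonyl carbon (C8, next to the ring CH2) and leave the ketone beside the gem-dimethyl carbon, while the same conditions exchange the dimethyl acetal for the diisobutyl acetal so that a single compound is carried on after chromatographic removal of any regioisomeric enol ether.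

Step 4
Reactants: 7 (±)-5-[bis(2-methylpropoxy)methyl]-6,6-dimethyl-3-(2-methylpropoxy)cyclohex-2-en-1-one
Product: 8 (±)-6,6-dimethyl-3-(2-methylpropoxy)-5-oxocyclohex-3-ene-1-carbaldehyde
Conditions: pyridinium p-toluenesulfonate (cat.), acetone/H2O, 45 °C
Reagents that add atoms: water, O
Why: Mild acid-catalysed acetal hydrolysis proceeds through the oxocarbenium ion much faster than hydrolysis of the conjugated and weakly basic vinylogous ester, so the aldehyde should be released selectively, its C6 centre being racemic by design.

Step 5
Reactants: 8 (±)-6,6-dimethyl-3-(2-methylpropoxy)-5-oxocyclohex-3-ene-1-carbaldehyde; 9 but-3-en-2-one (methyl vinyl ketone)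
Product: 11 (6R)-1,1-dimethyl-4-(2-methylpropoxy)spiro[5.5]undeca-3,7-diene-2,9-dione, via keto aldehyde Michael adduct 10 (not isolated)
Conditions: 9-amino-9-deoxy-epi-quinidine or 9-amino-9-deoxy-epi-quinine (20 mol %, the one that delivers (6R)-11), CF3CO2H (40 mol %), 9 (3 equiv, slow addition), PhMe, 25 °C, then 60 °C
Reagents that add atoms: none
Why: The primary amine condenses only with the aldehyde of 8 and, because the C6–H is lost, both enantiomers give the same exocyclic enamine with nitrogen on the C7 (CH2) side, away from the C11 gem-dimethyl group; this enamine adds through C6 to the terminal carbon of 9 (Michael addition, C5–C6 bond), and after hydrolysis to 10 the methyl ketone, as its enamine or enol, attacks the aldehyde carbon (C2–C1 bond) and loses water to give the conjugated C1=C2 enone. The closest known reaction type is the amine-catalysed Michael–aldol (Robinson-type) annulation of α-branched aldehydes with vinyl ketones to 4,4-disubstituted cyclohexenones, in its enantioselective form with cinchona-derived primary amines and an acid cocatalyst. Ring B is closed by a 6-(enolendo)-exo-trig aldol addition that dehydration makes irreversible. The only new stereocentre, C6, is set in the Michael step, where the fixed enamine geometry and the face shielding by the protonated cinchona scaffold are expected to deliver the (6R) product from either enantiomer of 8. The step needs chemoselectivity between two carbonyl groups and a single direction of aldolisation; the first is secured because the C10 carbonyl is a deactivated vinylogous ester beside the quaternary C11 (which also rules out pyrrole formation from this 1,4-keto aldehyde), the second because the quaternary aldehyde of 10 cannot enolise and only the methyl terminus of the ketone reaches it through a six-membered transition state.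

Step 6
Reactants: 11 (6R)-1,1-dimethyl-4-(2-methylpropoxy)spiro[5.5]undeca-3,7-diene-2,9-dione
Product: 13 (6R,8S)-8-bromo-1,1-dimethyl-4-(2-methylpropoxy)spiro[5.5]undec-3-ene-2,9-dione, via trimethylsilyl enol ether 12 (not isolated)
Conditions: LiBH(s-Bu)3, THF, −78 °C; Me3SiCl, Et3N, −78 → 0 °C; pentane filtration, concentration; NBS, THF, −78 → 0 °C
Reagents that add atoms: N-bromosuccinimide, O=C1CCC(=O)N1Br
Why: Conjugate hydride delivery to the ring-B enone (the vinylogous ester carbonyl is deactivated and neopentyl) gives the C2=C3 enolate regiospecifically, which is trapped on oxygen and brominated at C2 (silyl enol ether bromination) from the face away from the axial C7 methylene of ring A, so that bromine should end up equatorial and cis to C11, which is also the thermodynamically preferred C2 epimer.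

Step 7
Reactants: 13 (6R,8S)-8-bromo-1,1-dimethyl-4-(2-methylpropoxy)spiro[5.5]undec-3-ene-2,9-dione
Product: 14 (6R,8S,9R)-8-bromo-9-hydroxy-1,1,9-trimethyl-4-(2-methylpropoxy)spiro[5.5]undec-3-en-2-one
Conditions: MeMgBr, CeCl3, THF, −78 °C; sat. aq. NH4Cl
Reagents that add atoms: methylmagnesium bromide, C[Mg]Br
Why: Chemoselective 1,2-addition of the weakly basic organocerium reagent to the activated α-bromo ketone (the vinylogous ester is far less electrophilic, and enolisation or bromide displacement should not compete at −78 °C) gives the tertiary bromohydrin, expected mainly by equatorial attack (axial hydroxyl, as drawn), any C3 epimer being carried along because step 8 ionises this centre.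

Step 8
Reactants: 14 (6R,8S,9R)-8-bromo-9-hydroxy-1,1,9-trimethyl-4-(2-methylpropoxy)spiro[5.5]undec-3-en-2-one
Product: 15 (6R,8S,9S)-8-bromo-9-chloro-1,1,9-trimethyl-4-(2-methylpropoxy)spiro[5.5]undec-3-en-2-one
Conditions: HCl (g), CH2Cl2, 4 Å molecular sieves, −20 → 0 °C
Reagents that add atoms: hydrogen chloride, Cl
Why: Hydrogen chloride converts the tertiary alcohol into the tertiary chloride by ionisation at C3 (SN1 substitution), and the neighbouring C2 bromine is expected to bridge the cation from its own face (anchimeric assistance through a bromonium ion) so that chloride enters the more substituted carbon C3 anti to bromine, which sets the trans C2–Br/C3–Cl arrangement from either carbinol epimer.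

Step 9
Reactants: 15 (6R,8S,9S)-8-bromo-9-chloro-1,1,9-trimethyl-4-(2-methylpropoxy)spiro[5.5]undec-3-en-2-one
Product: 16 (6R,8S,9S)-4,8-dibromo-9-chloro-5,5,9-trimethylspiro[5.5]undec-3-en-2-one
Conditions: (COBr)2, CH2Cl2, 0 °C → rt
Reagents that add atoms: oxalyl bromide, O=C(Br)C(=O)Br
Why: Oxalyl bromide acylates the carbonyl oxygen on C10, bromide then adds to C10 and expels the oxalate as CO and CO2, and dealkylation of the C8 oxocarbenium ion by bromide gives the transposed β-bromo enone (vinylogous ester to β-halo enone conversion) with bromine on C10 beside the gem-dimethyl carbon, the ring-B halides being inert to these non-basic conditions.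

Step 10
Reactants: 16 (6R,8S,9S)-4,8-dibromo-9-chloro-5,5,9-trimethylspiro[5.5]undec-3-en-2-one
Product: 19 (6S,8S,9S)-4,8-dibromo-9-chloro-5,5,9-trimethyl-1-methylidenespiro[5.5]undec-3-en-2-one, via Mannich base 17 (not isolated), via trimethylammonium iodide 18 (not isolated)
Conditions: LiN(SiMe3)2, THF, −78 °C; [Me2N=CH2]I, −78 → 0 °C; MeI, CH2Cl2, rt; aq. NaHCO3
Reagents that add atoms: N,N-dimethylmethyleneiminium iodide (Eschenmoser's salt), C=[N+](C)C.[I-]
Why: Deprotonation of the C8 ketone can only occur at C7 (C9 is vinylic and C11 quaternary), and the cross-conjugated enolate should undergo a Mannich reaction with the iminium salt, after which quaternisation and mild base-induced elimination of trimethylamine give the exocyclic enone (Eschenmoser methylenation) without strong base being present long enough to dehydrohalogenate ring B.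

Step 11
Reactants: 19 (6S,8S,9S)-4,8-dibromo-9-chloro-5,5,9-trimethyl-1-methylidenespiro[5.5]undec-3-en-2-one
Product: 20 (2R,6S,8S,9S)-4,8-dibromo-9-chloro-5,5,9-trimethyl-1-methylidenespiro[5.5]undec-3-en-2-ol (CNP0228180.1)
Conditions: (S)-1-methyl-3,3-diphenyltetrahydro-1H,3H-pyrrolo[1,2-c][1,3,2]oxazaborole ((S)-Me-CBS, 0.5 equiv), catecholborane, PhMe, −78 °C; MeOH, aq. NaHCO3
Reagents that add atoms: none
Why: Corey–Bakshi–Shibata reduction delivers hydride to the ketone in a 1,2 sense under reagent control, the C7 side (fully substituted sp2 carbon beside the spiro centre) acting as the large and the C9 vinyl CH as the small substituent, so that the (S)-oxazaborolidine should give the (8R) carbinol (C2 in the systematic name) irrespective of the weak intrinsic facial bias of the nearly symmetric ring A.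

Compound list
1 | 2,2-dimethoxyacetaldehyde | COC(OC)C=O | starting material
2 | 1-(triphenylphosphoranylidene)propan-2-one | CC(=O)C=P(c1ccccc1)(c1ccccc1)c1ccccc1 | starting material
3 | (E)-5,5-dimethoxypent-3-en-2-one | COC(OC)/C=C/C(C)=O | intermediate
4 | methyl 2-methylpropanoate (methyl isobutyrate) | COC(=O)C(C)C | starting material
5 | keto ester Michael adduct, methyl 3-(dimethoxymethyl)-2,2-dimethyl-5-oxohexanoate (racemic, not isolated) | COC(=O)C(C)(C)C(CC(C)=O)C(OC)OC | intermediate
6 | (±)-5-(dimethoxymethyl)-4,4-dimethylcyclohexane-1,3-dione | COC(OC)C1CC(=O)CC(=O)C1(C)C | intermediate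
7 | (±)-5-[bis(2-methylpropoxy)methyl]-6,6-dimethyl-3-(2-methylpropoxy)cyclohex-2-en-1-one | CC(C)COC(OCC(C)C)C1CC(OCC(C)C)=CC(=O)C1(C)C | intermediate
8 | (±)-6,6-dimethyl-3-(2-methylpropoxy)-5-oxocyclohex-3-ene-1-carbaldehyde | O=CC1CC(OCC(C)C)=CC(=O)C1(C)C | intermediate
9 | but-3-en-2-one (methyl vinyl ketone) | C=CC(C)=O | starting material
10 | keto aldehyde Michael adduct, (1S)-6,6-dimethyl-3-(2-methylpropoxy)-5-oxo-1-(3-oxobutyl)cyclohex-3-ene-1-carbaldehyde (not isolated) | O=C[C@@]1(CCC(C)=O)CC(OCC(C)C)=CC(=O)C1(C)C | intermediate
11 | (6R)-1,1-dimethyl-4-(2-methylpropoxy)spiro[5.5]undeca-3,7-diene-2,9-dione | C1C(OCC(C)C)=CC(=O)C(C)(C)[C@]12CCC(=O)C=C2 | intermediate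
12 | trimethylsilyl enol ether, (6S)-1,1-dimethyl-4-(2-methylpropoxy)-9-(trimethylsilyloxy)spiro[5.5]undeca-3,8-dien-2-one (not isolated) | C1C(OCC(C)C)=CC(=O)C(C)(C)[C@]12CCC(O[Si](C)(C)C)=CC2 | intermediate
13 | (6R,8S)-8-bromo-1,1-dimethyl-4-(2-methylpropoxy)spiro[5.5]undec-3-ene-2,9-dione | C1C(OCC(C)C)=CC(=O)C(C)(C)[C@]12CCC(=O)[C@@H](Br)C2 | intermediate
14 | (6R,8S,9R)-8-bromo-9-hydroxy-1,1,9-trimethyl-4-(2-methylpropoxy)spiro[5.5]undec-3-en-2-one (major C9 epimer) | C1C(OCC(C)C)=CC(=O)C(C)(C)[C@]12CC[C@@](C)(O)[C@@H](Br)C2 | intermediate
15 | (6R,8S,9S)-8-bromo-9-chloro-1,1,9-trimethyl-4-(2-methylpropoxy)spiro[5.5]undec-3-en-2-one | C1C(OCC(C)C)=CC(=O)C(C)(C)[C@]12CC[C@](C)(Cl)[C@@H](Br)C2 | intermediate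
16 | (6R,8S,9S)-4,8-dibromo-9-chloro-5,5,9-trimethylspiro[5.5]undec-3-en-2-one | C1C(=O)C=C(Br)C(C)(C)[C@]12CC[C@](C)(Cl)[C@@H](Br)C2 | intermediate
17 | Mannich base, 4,8-dibromo-9-chloro-1-[(dimethylamino)methyl]-5,5,9-trimethylspiro[5.5]undec-3-en-2-one (C1 epimers, other centres as in 16, not isolated) | CN(C)CC1C(=O)C=C(Br)C(C)(C)[C@]12CC[C@](C)(Cl)[C@@H](Br)C2 | intermediate
18 | trimethylammonium iodide of 17 (C1 epimers, other centres as in 16, not isolated) | C[N+](C)(C)CC1C(=O)C=C(Br)C(C)(C)[C@]12CC[C@](C)(Cl)[C@@H](Br)C2.[I-] | intermediate
19 | (6S,8S,9S)-4,8-dibromo-9-chloro-5,5,9-trimethyl-1-methylidenespiro[5.5]undec-3-en-2-one | C=C1C(=O)C=C(Br)C(C)(C)[C@]12CC[C@](C)(Cl)[C@@H](Br)C2 | intermediate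
20 | (2R,6S,8S,9S)-4,8-dibromo-9-chloro-5,5,9-trimethyl-1-methylidenespiro[5.5]undec-3-en-2-ol (CNP0228180.1) | C=C1[C@H](O)C=C(Br)C(C)(C)[C@]12CC[C@](C)(Cl)[C@@H](Br)C2 | target

Total step count: 11
Longest linear sequence: 11 steps (1 to 20)

Steps most likely to fail

Step 5 (key step). Enamine formation and C–C bond formation at the congested C6 (a quaternary centre is made next to the quaternary C11) may be slow. The catalyst may be consumed by alkylation with the vinyl ketone or by exchange at the enol ether, and the facial discrimination may be insufficient. The fallback sets out from 8 and uses racemic chemistry followed by resolution. Base-catalysed Michael addition of 8 to 9 (DBU cat., THF, rt) would give the racemic keto aldehyde F1. Acid-catalysed aldol condensation (p-toluenesulfonic acid, PhMe, reflux, water removal) would give the racemic spiro dienedione F2. Separation of the enantiomers by preparative chromatography on a chiral stationary phase returns to the route at 11.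

Step 8. Ionisation at C3 may occur without participation of the neighbouring bromine, which would erode the C3 configuration. The cation may also lose a proton, and the acid may cleave the enol ether of ring A. The fallback sets out from 11 and installs both ring-B halogens by anti addition to an alkene. Conjugate reduction with LiBH(s-Bu)3 and trapping with PhNTf2 would give the C2=C3 enol triflate F3. Negishi coupling (Me2Zn, Pd(PPh3)4, THF) would give the ring-B trisubstituted alkene F4, which carries the C15 methyl group. Transposition with (COBr)2 as in step 9 would give the bromo enone alkene F5. Bromochlorination with Bu4N[BrCl2] (CH2Cl2, −78 → 0 °C) adds bromine to C2 and chloride to the tertiary C3 in an anti sense and comes back to the route at 16. Here the C2 configuration rests on bromonium formation on the face away from the axial C7 methylene, and a C2/C3 diastereomer would be removed by chromatography.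

Step 10. Carbon–carbon bond formation at the neopentyl C7 enolate carbon may be slow. The amide base may cause dehydrohalogenation in ring B or addition–elimination at the bromo enone. The fallback sets out from 16 and avoids strong base. Soft enolisation (Me3SiOTf, Et3N, CH2Cl2, 0 °C) would give the silyl dienol ether F6. Mukaiyama aldol reaction with aqueous formaldehyde catalysed by Yb(OTf)3 (THF, rt) would give the hydroxymethyl ketone F7. Mesylation and elimination (MsCl, Et3N, CH2Cl2, 0 °C → rt) comes back to the route at 19.

Further compounds
F1 | step 5 | racemic keto aldehyde, (±)-6,6-dimethyl-3-(2-methylpropoxy)-5-oxo-1-(3-oxobutyl)cyclohex-3-ene-1-carbaldehyde | CC(=O)CCC1(C=O)CC(OCC(C)C)=CC(=O)C1(C)C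
F2 | step 5 | racemic spiro dienedione, (±)-1,1-dimethyl-4-(2-methylpropoxy)spiro[5.5]undeca-3,7-diene-2,9-dione | CC(C)COC1=CC(=O)C(C)(C)C2(C1)CCC(=O)C=C2
F3 | step 8 | C2=C3 enol triflate, 1,1-dimethyl-4-(2-methylpropoxy)-2-oxospiro[5.5]undeca-3,8-dien-9-yl trifluoromethanesulfonate (spiro centre as in 12) | C1C(OCC(C)C)=CC(=O)C(C)(C)[C@]12CCC(OS(=O)(=O)C(F)(F)F)=CC2
F4 | step 8 | ring-B trisubstituted alkene, 1,1,9-trimethyl-4-(2-methylpropoxy)spiro[5.5]undeca-3,8-dien-2-one (spiro centre as in 12) | C1C(OCC(C)C)=CC(=O)C(C)(C)[C@]12CCC(C)=CC2
F5 | step 8 | bromo enone alkene, 4-bromo-5,5,9-trimethylspiro[5.5]undeca-3,8-dien-2-one (spiro centre as in 12) | C1C(=O)C=C(Br)C(C)(C)[C@]12CCC(C)=CC2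
F6 | step 10 | silyl dienol ether, [4,8-dibromo-9-chloro-5,5,9-trimethylspiro[5.5]undeca-1,3-dien-2-yl]oxy(trimethyl)silane (centres as in 16) | C1=C(O[Si](C)(C)C)C=C(Br)C(C)(C)[C@]12CC[C@](C)(Cl)[C@@H](Br)C2
F7 | step 10 | hydroxymethyl ketone, 4,8-dibromo-9-chloro-1-(hydroxymethyl)-5,5,9-trimethylspiro[5.5]undec-3-en-2-one (C1 epimers, other centres as in 16) | OCC1C(=O)C=C(Br)C(C)(C)[C@]12CC[C@](C)(Cl)[C@@H](Br)C2
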